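If both steps of the round can run backwards, the chair opened, then the first question is where this flask must stop, and how fast it gets there comes second.

the same everywhere: substrate 1.0 mM (fed, over 2.0 min); time 2.5 min
- beta: precatalyst 50 µM; the fed solution adds 1.0 times the starting volume
- epsilon: precatalyst 80 µM; the fed solution adds 1.0 times the starting volume
- gamma: precatalyst 120 µM; the fed solution adds 1.0 times the starting volume

    substrate + free catalyst ⇌ catalyst intermediate (K1 = 490 L mol⁻¹, k1 = 1200 L mol⁻¹ s⁻¹)
    catalyst intermediate ⇌ free catalyst + product (K2 = 3.8 × 10⁻⁴ M, k2 = 1.2 s⁻¹)
    precatalyst → free catalyst (k3 = 0.17 s⁻¹)

* amount of product at the end, in percent of the substrate charged for beta, epsilon, gamma, in this order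
* how the row runs (rises, then falls / rises all the way / falls, then rises / falls all the way / hardly changes)

- charges are per starting volume, the dose included; the dosed solution carries all of it
- "hardly changes" means that all values lie within two and a half points (for a concentration: within two and a half percent of the largest)
- run time (beta): 2.5 min

I argued first, at the board, in fractions of the charge. Multiplying the two equilibrium constants cancels the catalyst, so at rest product over substrate is 0.186, whatever the volume. That ratio over one plus itself gives 15.7%: the ceiling share, the part of the unbound substrate and product that stands as product at equilibrium. The field calls such an end thermodynamic control.

A colleague objected that the catalyst holds some of the charge. I answered that substrate near the ceiling, in the doubled volume, puts 17.1% of the catalyst into catalyst intermediate. So the ceiling share, scaled down by that bound part of the charge, gives 15.6% for beta and 15.4% for gamma. These are 0.20 percentage points apart, so I expected a row that hardly changes.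

The chair asked about speed. I said the precatalyst has a half-life of 4.08 s, short against the 2.0 min feed. In beta the forward flow of the second step at that bound share, 0.616 min⁻¹ in fractions of the charge, is larger than the 0.0785 min⁻¹ the ceiling asks of the feed. That flow is gross, though, so I expected beta slightly under my figure without putting a number on the lag.

The maker of the forecast then reported 15.1%, 15.4% and 15.4%, a row that hardly changes, on the ground that “the reversible cycle caps product”. For beta this stands below my figure, and for gamma it matches.

The simulation gives 15.1%, 15.4% and 15.4%, and the row hardly changes.

In beta the relaxation half-life of catalyst intermediate with free catalyst and product by the second step alone, both ways together at the asked time, is 0.461 s, short against the 2.5 min of the run, and product stands at 15.1%, which is 0.50 points under the ceiling share less the bound part. In gamma, whose product does not move with a longer run, the ceiling share 15.7% less the bound 2.05% of the charge, taken in proportion, gives 15.4% against the 15.4% in the flask.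

The constants used here are invented, and the outcome is calculated.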